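Locants: plain numbers for the flavone without the methoxy group (O1 to C8a, ring B C1' to C6'), double primes for the 8-aryl flavone, triple primes for its ring B.
Enabling feature: the two 4-pyranone rings C (O1, C2, C3, C4, C4a, C8a and the double-primed set) flank the C3'–C8'' biaryl bond. Each is a dehydrated aryl 1,3-diketone whose ring oxygen (O1, O1'') is a phenol oxygen ortho to the C4 (C4'') ketone, so an aroyl group parked on that oxygen can be passed to the acetyl carbon.
Cuts, in retrosynthetic order: six benzyl–O bonds; O1–C2 and O1''–C2''; C2–C3 and C2''–C3'' together; the two aryl ester C–O bonds; C3'–C8''.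
Forward: one dibenzylated phloroacetophenone supplies both rings A. Its 3-iodide is joined to a ring B boronate first, the two esters are attached, both acyl groups migrate in one operation, both rings C close in one acid step, and hydrogenolysis ends the route.
C2 travels as an aldehyde until the crowded C8a'' phenol has been acylated, so no hydroxy acid ever has to be activated.
Stereochemistry: the target has no stereocentre and its biaryl axis carries no descriptor, so nothing has to be set.

Key step: step 10

Remark: the C3'–C8'' axis is taken as configurationally unassigned, so no control of axial chirality is attempted. Commercial 2',4',6'-trihydroxyacetophenone is a monohydrate and is dried before use.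

Step 1
Reactants: 1 2',4',6'-trihydroxyacetophenone
Product: 2 2-hydroxy-4,6-bis(benzyloxy)acetophenone
Conditions: BnBr (2.1 equiv), K2CO3, DMF, rt → 60 °C
Reagents that add atoms: benzyl bromide, BrCc1ccccc1
Why: Williamson ether synthesis: carbonate alkylates the para hydroxyl and one of the two equivalent ortho hydroxyls, after which the last one is tied up in a hydrogen bond to the acetyl oxygen and should stay free at this stoichiometry.

Step 2
Reactants: 2 2-hydroxy-4,6-bis(benzyloxy)acetophenone
Product: 3 1-[4,6-bis(benzyloxy)-2-hydroxy-3-iodophenyl]ethanone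
Conditions: NIS (1.0 equiv), DMF, rt, dark
Reagents that add atoms: N-iodosuccinimide, O=C1CCC(=O)N1I
Why: Electrophilic aromatic iodination: under neutral conditions NIS attacks chelated 2-hydroxy-4,6-dialkoxyaryl ketones next to the free hydroxyl, so iodine should enter C3 (the future C8'') and not C5 between the two benzyl ethers.

Step 3
Reactants: 4 3-bromo-4-hydroxybenzaldehyde
Product: 5 4-(benzyloxy)-3-bromobenzaldehyde
Conditions: BnBr, K2CO3, DMF, rt
Reagents that add atoms: benzyl bromide, BrCc1ccccc1
Why: Williamson ether synthesis on an acidic para-formyl phenol that has no competing nucleophilic site.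

Step 4
Reactants: 5 4-(benzyloxy)-3-bromobenzaldehyde
Product: 6 4-(benzyloxy)-3-(4,4,5,5-tetramethyl-1,3,2-dioxaborolan-2-yl)benzaldehyde
Conditions: B2pin2, PdCl2(dppf) (3 mol %), KOAc, 1,4-dioxane, 85 °C
Reagents that add atoms: bis(pinacolato)diboron, CC1(C)OB(OC1(C)C)B1OC(C)(C)C(C)(C)O1
Why: Miyaura borylation: the acetate base is too weak to touch the aldehyde or to start homocoupling, and ortho-alkoxy aryl bromides are standard substrates.

Step 5
Reactants: 3 1-[4,6-bis(benzyloxy)-2-hydroxy-3-iodophenyl]ethanone; 6 4-(benzyloxy)-3-(4,4,5,5-tetramethyl-1,3,2-dioxaborolan-2-yl)benzaldehyde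
Product: 7 3-[3-acetyl-4,6-bis(benzyloxy)-2-hydroxyphenyl]-4-(benzyloxy)benzaldehyde
Conditions: Pd(OAc)2 (5 mol %), SPhos (10 mol %), K3PO4, 1,4-dioxane/H2O, degassed, 90 °C
Reagents that add atoms: none
Why: Suzuki–Miyaura coupling: the bulky, electron-rich biarylphosphine suits the tri-ortho-substituted C3'–C8'' bond, and the ketone, present as its chelated phenoxide, should not be enolised by phosphate and so should leave the aldehyde alone.

Step 6
Reactants: 8 vanillic acid
Product: 9 4-(benzyloxy)-3-methoxybenzoic acid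
Conditions: BnBr, NaOH, EtOH/H2O, reflux; then aq. HCl
Reagents that add atoms: benzyl bromide, BrCc1ccccc1
Why: Williamson ether synthesis on the dianion, in which the phenoxide is the better nucleophile and hot hydroxide keeps the carboxyl group unesterified.

Step 7
Reactants: 9 4-(benzyloxy)-3-methoxybenzoic acid; 7 3-[3-acetyl-4,6-bis(benzyloxy)-2-hydroxyphenyl]-4-(benzyloxy)benzaldehyde
Product: 11 2-acetyl-3,5-bis(benzyloxy)-6-[2-(benzyloxy)-5-formylphenyl]phenyl 4-(benzyloxy)-3-methoxybenzoate, via O-benzylvanilloyl chloride 10 (not isolated)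
Conditions: (COCl)2, DMF (cat.), CH2Cl2, 0 °C → rt, evaporate; then 7, Et3N, DMAP (cat.), CH2Cl2, 0 °C → rt
Reagents that add atoms: oxalyl chloride, O=C(Cl)C(=O)Cl (chlorine of 10; none of its atoms stays in 11)
Why: Acid chloride formation followed by DMAP-catalysed O-acylation (Einhorn type): the acylpyridinium ion is reactive enough for the phenol wedged between the acetyl group and the aryl ring, and the aldehyde offers no acylable site.

Step 8
Reactants: 11 2-acetyl-3,5-bis(benzyloxy)-6-[2-(benzyloxy)-5-formylphenyl]phenyl 4-(benzyloxy)-3-methoxybenzoate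
Product: 12 3-{3-acetyl-4,6-bis(benzyloxy)-2-[(4-benzyloxy-3-methoxybenzoyl)oxy]phenyl}-4-(benzyloxy)benzoic acid
Conditions: NaClO2, NaH2PO4, 2-methyl-2-butene, t-BuOH/THF/H2O, 0 °C → rt
Reagents that add atoms: sodium chlorite, [Na+].[O-]Cl=O
Why: Pinnick oxidation: buffered chlorous acid converts the aldehyde into the acid at a pH that leaves the aryl ester, the methyl ketone and the benzyl ethers alone, and the alkene traps hypochlorous acid before it can chlorinate C6''.

Step 9
Reactants: 12 3-{3-acetyl-4,6-bis(benzyloxy)-2-[(4-benzyloxy-3-methoxybenzoyl)oxy]phenyl}-4-(benzyloxy)benzoic acid; 2 2-hydroxy-4,6-bis(benzyloxy)acetophenone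
Product: 13 2-acetyl-3,5-bis(benzyloxy)phenyl 3-{3-acetyl-4,6-bis(benzyloxy)-2-[(4-benzyloxy-3-methoxybenzoyl)oxy]phenyl}-4-(benzyloxy)benzoate (the biaryl bis(ortho-acyloxyacetophenone) diester)
Conditions: DCC, DMAP (cat.), CH2Cl2, 0 °C → rt
Reagents that add atoms: none
Why: Steglich esterification: 12 has no free hydroxyl left, so the activated acid can only meet the phenol of 2, a substrate class routinely esterified this way ahead of an acyl migration.

Step 10
Reactants: 13 biaryl bis(ortho-acyloxyacetophenone) diester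
Product: 15 bis(1,3-diketone) bisphenol 1-[4,6-bis(benzyloxy)-3-{2-(benzyloxy)-5-[3-(2,4-bis(benzyloxy)-6-hydroxyphenyl)-3-oxopropanoyl]phenyl}-2-hydroxyphenyl]-3-[4-(benzyloxy)-3-methoxyphenyl]propane-1,3-dione, via dilithium bis-enolate 14 (not isolated)
Conditions: 13 added to LiN(SiMe3)2 (6 equiv), THF, −78 °C → 0 °C; then cold aq. HCl
Reagents that add atoms: LiN(SiMe3)2, [Li]N([Si](C)(C)C)[Si](C)(C)C (lithium of 14; none of its atoms stays in 15)
Why: The excess amide deprotonates both acetyl groups at low temperature to give 14, and on warming each enolate carbon adds to the aryl ester carbonyl held ortho to it through a six-membered cyclic transition state, after which collapse of the tetrahedral alkoxide expels the phenoxide of the same ring and leaves the new C2–C3 and C2''–C3'' bonds. The closest known reaction is the Baker–Venkataraman rearrangement of ortho-aroyloxyacetophenones with lithium amide bases, run here at two sites of one molecule. No ring is closed and no stereocentre is created, so the step is an isomerisation that adds two skeletal bonds. The selectivity needed is that each enolate takes the ester on its own ring, which the ortho relationship secures, because crossover to the other ester would need a medium-ring transition state across the twisted biaryl and intermolecular attack is held back by dilution and inverse addition. The further equivalents of base turn each diketone into its chelated lithium enolate, which makes the transfer irreversible and guards against retro-Claisen cleavage. Since the vanilloyl group sits on the oxygen next to C8'', the phenoxide released is O1'' on C8a'', which fixes the 8-aryl and excludes the 6-aryl connectivity.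

Step 11
Reactants: 15 bis(1,3-diketone) bisphenol
Product: 16 5,7,4',5'',7'',4'''-hexa-O-benzyl-3'''-methoxy-3',8''-biflavone
Conditions: TsOH·H2O (cat.), toluene, 90 °C
Reagents that add atoms: none
Why: Acid-catalysed cyclodehydration of ortho-hydroxyaryl 1,3-diketones: each freed phenol oxygen adds 6-exo-trig to the aroyl carbonyl of its own diketone and loss of water gives the 4-pyranone, with only one hydroxyl available per diketone and a catalytic sulfonic acid that should spare the benzyl ethers.

Step 12
Reactants: 16 5,7,4',5'',7'',4'''-hexa-O-benzyl-3'''-methoxy-3',8''-biflavone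
Product: 17 8-[5-(5,7-dihydroxy-4-oxo-4H-chromen-2-yl)-2-hydroxyphenyl]-5,7-dihydroxy-2-(4-hydroxy-3-methoxyphenyl)-4H-chromen-4-one (CNP0179340.0)
Conditions: H2 (1 atm), Pd/C (10 %), THF/MeOH, rt
Reagents that add atoms: none
Why: Catalytic hydrogenolysis of aryl benzyl ethers, which on flavones is faster than saturation of the C2–C3 double bond and leaves the aryl methyl ether untouched.

Compound list
1 | 2',4',6'-trihydroxyacetophenone | CC(=O)c1c(O)cc(O)cc1O | starting material
2 | 2-hydroxy-4,6-bis(benzyloxy)acetophenone | CC(=O)c1c(O)cc(OCc2ccccc2)cc1OCc1ccccc1 | intermediate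
3 | 1-[4,6-bis(benzyloxy)-2-hydroxy-3-iodophenyl]ethanone | CC(=O)c1c(O)c(I)c(OCc2ccccc2)cc1OCc1ccccc1 | intermediate
4 | 3-bromo-4-hydroxybenzaldehyde | O=Cc1ccc(O)c(Br)c1 | starting material
5 | 4-(benzyloxy)-3-bromobenzaldehyde | O=Cc1ccc(OCc2ccccc2)c(Br)c1 | intermediate
6 | 4-(benzyloxy)-3-(4,4,5,5-tetramethyl-1,3,2-dioxaborolan-2-yl)benzaldehyde | O=Cc1ccc(OCc2ccccc2)c(B2OC(C)(C)C(C)(C)O2)c1 | intermediate
7 | 3-[3-acetyl-4,6-bis(benzyloxy)-2-hydroxyphenyl]-4-(benzyloxy)benzaldehyde | CC(=O)c1c(OCc2ccccc2)cc(OCc2ccccc2)c(-c2cc(C=O)ccc2OCc2ccccc2)c1O | intermediate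
8 | vanillic acid | COc1cc(C(=O)O)ccc1O | starting material
9 | 4-(benzyloxy)-3-methoxybenzoic acid | COc1cc(C(=O)O)ccc1OCc1ccccc1 | intermediate
10 | 4-(benzyloxy)-3-methoxybenzoyl chloride (O-benzylvanilloyl chloride, not isolated) | COc1cc(C(=O)Cl)ccc1OCc1ccccc1 | intermediate
11 | 2-acetyl-3,5-bis(benzyloxy)-6-[2-(benzyloxy)-5-formylphenyl]phenyl 4-(benzyloxy)-3-methoxybenzoate | CC(=O)c1c(OCc2ccccc2)cc(OCc2ccccc2)c(-c2cc(C=O)ccc2OCc2ccccc2)c1OC(=O)c1ccc(OCc2ccccc2)c(OC)c1 | intermediate
12 | 3-{3-acetyl-4,6-bis(benzyloxy)-2-[(4-benzyloxy-3-methoxybenzoyl)oxy]phenyl}-4-(benzyloxy)benzoic acid | CC(=O)c1c(OCc2ccccc2)cc(OCc2ccccc2)c(-c2cc(C(=O)O)ccc2OCc2ccccc2)c1OC(=O)c1ccc(OCc2ccccc2)c(OC)c1 | intermediate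
13 | biaryl bis(ortho-acyloxyacetophenone) diester | CC(=O)c1c(OCc2ccccc2)cc(OCc2ccccc2)c(-c2cc(C(=O)Oc3cc(OCc4ccccc4)cc(OCc4ccccc4)c3C(C)=O)ccc2OCc2ccccc2)c1OC(=O)c1ccc(OCc2ccccc2)c(OC)c1 | intermediate
14 | dilithium bis-enolate of 13 (not isolated) | C=C(O[Li])c1c(OCc2ccccc2)cc(OCc2ccccc2)c(-c2cc(C(=O)Oc3cc(OCc4ccccc4)cc(OCc4ccccc4)c3C(=C)O[Li])ccc2OCc2ccccc2)c1OC(=O)c1ccc(OCc2ccccc2)c(OC)c1 | intermediate
15 | bis(1,3-diketone) bisphenol | O=C(CC(=O)c1ccc(OCc2ccccc2)c(OC)c1)c1c(OCc2ccccc2)cc(OCc2ccccc2)c(-c2cc(C(=O)CC(=O)c3c(O)cc(OCc4ccccc4)cc3OCc3ccccc3)ccc2OCc2ccccc2)c1O | intermediate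
16 | 5,7,4',5'',7'',4'''-hexa-O-benzyl-3'''-methoxy-3',8''-biflavone | COc1cc(-c2cc(=O)c3c(OCc4ccccc4)cc(OCc4ccccc4)c(-c4cc(-c5cc(=O)c6c(OCc7ccccc7)cc(OCc7ccccc7)cc6o5)ccc4OCc4ccccc4)c3o2)ccc1OCc1ccccc1 | intermediate
17 | CNP0179340.0, 3'''-methoxy-3',8''-biapigenin | COc1cc(-c2cc(=O)c3c(O)cc(O)c(-c4cc(-c5cc(=O)c6c(O)cc(O)cc6o5)ccc4O)c3o2)ccc1O | target

Total step count: 12.
Longest linear sequence: 9 steps (steps 1, 2, 5, 7, 8, 9, 10, 11, 12; the branch through steps 3 and 4 is equally long).

Steps most likely to fail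

Step 5. Oxidative addition to the electron-rich iodide, which is flanked on both sides and present as its phenoxide, may be slow enough that protodeboronation of the boronate and hydrodeiodination take over. The fallback sets out from 3 and comes back at 7. It removes the phenoxide instead of pushing the catalyst. The phenol of 3 would be capped with MOMCl and i-Pr2NEt in refluxing CH2Cl2 to give 1-[4,6-bis(benzyloxy)-3-iodo-2-(methoxymethoxy)phenyl]ethanone F1. This neutral iodide would be coupled with 6 to give 3-[3-acetyl-4,6-bis(benzyloxy)-2-(methoxymethoxy)phenyl]-4-(benzyloxy)benzaldehyde F2. Aqueous HCl in THF at 40 °C would then remove the acetal, which the ortho-acetyl group makes labile, and return 7 with its benzyl ethers intact.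

Step 10. Acyl transfer at the crowded C8a'' ester may lag behind that at the open site, or an ester may be cleaved by intermolecular attack, so that half-rearranged and deacylated mixtures result. The fallback sets out from 12 and comes back at 16. It builds the two pyranones one after the other.
- Acid 12 would be treated with LiN(SiMe3)2 (one extra equivalent for the carboxylate) to give 3-{4,6-bis(benzyloxy)-3-[3-(4-benzyloxy-3-methoxyphenyl)-3-oxopropanoyl]-2-hydroxyphenyl}-4-(benzyloxy)benzoic acid F3.
- Acid-catalysed cyclodehydration would give the flavone acid 4-(benzyloxy)-3-[5,7-bis(benzyloxy)-2-(4-benzyloxy-3-methoxyphenyl)-4-oxo-4H-chromen-8-yl]benzoic acid F4.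
- Steglich esterification with 2 would give its 2-acetyl-3,5-bis(benzyloxy)phenyl ester F5.
- A single Baker–Venkataraman shift would give the flavone 1,3-diketone phenol F6.
- TsOH in toluene would close the second pyranone to 16.

Step 2. Positional selectivity may be poor (attack at C5 between the two benzyl ethers), or a second iodination may occur. The fallback sets out from 1 and comes back at 3. It iodinates while the ring is still symmetric. One equivalent of NIS at 0 °C would convert 1, whose two free ring positions are equivalent, into 2',4',6'-trihydroxy-3'-iodoacetophenone F7. Dibenzylation (BnBr, K2CO3, DMF) should then take the para hydroxyl and the less hindered ortho hydroxyl. The hydroxyl squeezed between iodine and acetyl should stay free, as partial alkylation of 3-substituted phloroacetophenones does, and this gives 3.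

Further compounds
F1 | step 5 | 1-[4,6-bis(benzyloxy)-3-iodo-2-(methoxymethoxy)phenyl]ethanone | CC(=O)c1c(OCOC)c(I)c(OCc2ccccc2)cc1OCc1ccccc1
F2 | step 5 | 3-[3-acetyl-4,6-bis(benzyloxy)-2-(methoxymethoxy)phenyl]-4-(benzyloxy)benzaldehyde | CC(=O)c1c(OCc2ccccc2)cc(OCc2ccccc2)c(-c2cc(C=O)ccc2OCc2ccccc2)c1OCOC
F3 | step 10 | 3-{4,6-bis(benzyloxy)-3-[3-(4-benzyloxy-3-methoxyphenyl)-3-oxopropanoyl]-2-hydroxyphenyl}-4-(benzyloxy)benzoic acid | O=C(CC(=O)c1ccc(OCc2ccccc2)c(OC)c1)c1c(OCc2ccccc2)cc(OCc2ccccc2)c(-c2cc(C(=O)O)ccc2OCc2ccccc2)c1O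
F4 | step 10 | 4-(benzyloxy)-3-[5,7-bis(benzyloxy)-2-(4-benzyloxy-3-methoxyphenyl)-4-oxo-4H-chromen-8-yl]benzoic acid | COc1cc(-c2cc(=O)c3c(OCc4ccccc4)cc(OCc4ccccc4)c(-c4cc(C(=O)O)ccc4OCc4ccccc4)c3o2)ccc1OCc1ccccc1
F5 | step 10 | 2-acetyl-3,5-bis(benzyloxy)phenyl ester of F4 | COc1cc(-c2cc(=O)c3c(OCc4ccccc4)cc(OCc4ccccc4)c(-c4cc(C(=O)Oc5cc(OCc6ccccc6)cc(OCc6ccccc6)c5C(C)=O)ccc4OCc4ccccc4)c3o2)ccc1OCc1ccccc1
F6 | step 10 | flavone 1,3-diketone phenol from the acyl shift of F5 | COc1cc(-c2cc(=O)c3c(OCc4ccccc4)cc(OCc4ccccc4)c(-c4cc(C(=O)CC(=O)c5c(O)cc(OCc6ccccc6)cc5OCc5ccccc5)ccc4OCc4ccccc4)c3o2)ccc1OCc1ccccc1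
F7 | step 2 | 2',4',6'-trihydroxy-3'-iodoacetophenone | CC(=O)c1c(O)cc(O)c(I)c1O
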